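**Strategy.** Everything rests on cutting the bond between C2 of the pyranone ring (ring C) and C1′ of the guaiacyl ring (ring B). In a chromone, C2 is the β-carbon of the vinylogous ester O1–C2=C3–C4=O. A rhodium/chiral-diene-catalysed 1,4-addition of a 3-methoxy-4-silyloxyphenylboronic acid to the flat, achiral 5-hydroxy-7-methoxy-6-prenylchromone should therefore join both halves and set C2 in one operation. The C3 hydroxyl is then placed trans to the new aryl group by oxidation of the derived silyl enol ether, and one fluoride treatment frees the three hydroxyl groups.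

Key step: step 6

Remark: the sense of induction is assigned by analogy with 1,4-additions to cyclohexenone, where the (S,S)-diene and (S)-binap give the (S)-3-aryl ketone, which maps onto (2S) here. If the sense proves opposite, the antipodal ligand is used.

**Step 1**
Reactants: 1 5,7-dihydroxy-4H-chromen-4-one
Product: 2 5-hydroxy-7-methoxy-4H-chromen-4-one
Conditions: MeI (1.1 equiv), K2CO3 (1.2 equiv), acetone, reflux
Reagents that add atoms: iodomethane, CI
Why: Williamson etherification; the 7-OH is the acidic, non-chelated phenol, whereas the 5-OH is held in a hydrogen bond to C4=O, so mono-methylation at O7 is expected.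

**Step 2**
Reactants: 2 5-hydroxy-7-methoxy-4H-chromen-4-one
Product: 3 7-methoxy-5-[(3-methylbut-2-en-1-yl)oxy]-4H-chromen-4-one
Conditions: prenyl bromide (1.5 equiv), K2CO3 (3 equiv), DMF, 60 °C
Reagents that add atoms: 1-bromo-3-methylbut-2-ene, CC(C)=CCBr
Why: Williamson O-alkylation of the chelated 5-phenol under more forcing, polar aprotic conditions that favour O- over C-alkylation.

**Step 3**
Reactants: 3 7-methoxy-5-[(3-methylbut-2-en-1-yl)oxy]-4H-chromen-4-one
Product: 4 5-hydroxy-7-methoxy-6-(3-methylbut-2-en-1-yl)-4H-chromen-4-one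
Conditions: Montmorillonite K10, CH2Cl2, 0 °C to rt
Reagents that add atoms: none
Why: clay-promoted formal [1,3] O-to-C prenyl shift of an aryl prenyl ether; the tight prenyl cation/phenol pair should recombine through the unsubstituted prenyl terminus at C6, the only free position ortho to O5, and the restored 5-OH···O=C4 hydrogen bond drives it.

**Step 4**
Reactants: 5 4-bromo-2-methoxyphenol
Product: 6 (4-bromo-2-methoxyphenoxy)tri(propan-2-yl)silane
Conditions: TIPSCl, imidazole, DMF, rt
Reagents that add atoms: chlorotri(propan-2-yl)silane, CC(C)[Si](Cl)(C(C)C)C(C)C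
Why: standard phenol silylation; the TIPS ether should survive the aqueous base of step 6 and masks the 4′-phenol, whose phenoxide could open the flavanone through a quinone methide and scramble C2.

**Step 5**
Reactants: 6 (4-bromo-2-methoxyphenoxy)tri(propan-2-yl)silane
Product: 9 [3-methoxy-4-(triisopropylsilyloxy)phenyl]boronic acid, via aryllithium 7 (not isolated), via lithium aryltriisopropoxyborate 8 (not isolated)
Conditions: n-BuLi, THF, −78 °C; B(OiPr)3, −78 °C to rt; 1 M HCl, 0 °C
Reagents that add atoms: triisopropyl borate, CC(C)OB(OC(C)C)OC(C)C; water, O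
Why: bromine–lithium exchange, trapping of the aryllithium as the borate and hydrolysis; the silyloxy group is para to the carbanion, so no silyl migration is expected.

**Step 6**
Reactants: 4 5-hydroxy-7-methoxy-6-(3-methylbut-2-en-1-yl)-4H-chromen-4-one; 9 [3-methoxy-4-(triisopropylsilyloxy)phenyl]boronic acid (2.5 equiv)
Product: 10 (2S)-5-hydroxy-7-methoxy-2-[3-methoxy-4-(triisopropylsilyloxy)phenyl]-6-(3-methylbut-2-en-1-yl)-2,3-dihydro-4H-chromen-4-one
Conditions: [RhCl(C2H4)2]2 (2.5 mol %), (S,S)-2,5-diphenylbicyclo[2.2.2]octa-2,5-diene (5.5 mol %), aq. KOH (0.2 equiv), 1,4-dioxane/H2O 10:1, 50 °C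
Reagents that add atoms: none
Why: Hayashi–Miyaura asymmetric 1,4-addition, a reaction type known for chromones: the aryl group passes from boron to a Rh(I)–OH species, the aryl–Rh bond adds syn across C2=C3 of the pyranone ring with the aryl going to C2, and water protonates the resulting oxa-π-allyl rhodium enolate at C3 and regenerates Rh–OH. No ring is closed. The C2 stereocentre is set by the C2-symmetric diene on rhodium, which should expose one enantioface of the coordinated C2=C3 bond and give (2S). The step needs 1,4- over 1,2-addition, no insertion into the prenyl alkene and no loss of C2 integrity afterwards: aryl–Rh adds to the electron-poor enone and not to an unactivated trisubstituted alkene, the 5-OH···O=C4 hydrogen bond activates the enone, and the TIPS ether blocks the 4′-phenoxide/quinone methide path to ring opening under the weakly basic conditions.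

**Step 7**
Reactants: 10 (2S)-5-hydroxy-7-methoxy-2-[3-methoxy-4-(triisopropylsilyloxy)phenyl]-6-(3-methylbut-2-en-1-yl)-2,3-dihydro-4H-chromen-4-one
Product: 11 (2S)-7-methoxy-2-[3-methoxy-4-(triisopropylsilyloxy)phenyl]-6-(3-methylbut-2-en-1-yl)-4,5-bis(trimethylsilyloxy)-2H-chromene
Conditions: TMSOTf (2.5 equiv), Et3N (4 equiv), CH2Cl2, −20 to 0 °C; pentane, filtration, concentration (used crude)
Reagents that add atoms: trimethylsilyl trifluoromethanesulfonate, C[Si](C)(C)OS(=O)(=O)C(F)(F)F
Why: soft enolisation (silyl triflate/amine) gives the C3=C4 silyl enol ether without a free enolate, which should avoid E1cB opening of the pyranone ring and keep C2 intact; the 5-OH is silylated in the same operation.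

**Step 8**
Reactants: 11 (2S)-7-methoxy-2-[3-methoxy-4-(triisopropylsilyloxy)phenyl]-6-(3-methylbut-2-en-1-yl)-4,5-bis(trimethylsilyloxy)-2H-chromene
Product: 13 (2R,3R)-3,5-dihydroxy-2-(4-hydroxy-3-methoxyphenyl)-7-methoxy-6-(3-methylbut-2-en-1-yl)-2,3-dihydro-4H-chromen-4-one (target), via silyloxy epoxide 12 (not isolated)
Conditions: trans-2-(phenylsulfonyl)-3-phenyloxaziridine (1.3 equiv), CHCl3, 25 to 50 °C; then KHF2 (6 equiv), MeOH/THF, rt
Reagents that add atoms: trans-2-(phenylsulfonyl)-3-phenyloxaziridine, O=S(=O)(c1ccccc1)N1OC1c1ccccc1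
Why: Rubottom-type oxidation with a Davis oxaziridine, which should transfer oxygen to the electron-rich silyl enol ether rather than to the prenyl alkene and from the face opposite to the 2-aryl group, fixing C3 as (R), trans to the aryl (also the thermodynamically preferred arrangement); bifluoride then collapses the silyloxy epoxide to the α-hydroxy ketone and cleaves both aryl silyl ethers under mildly acidic conditions that should not epimerise C2.

**Compound list**

1 | 5,7-dihydroxy-4H-chromen-4-one | O=c1ccoc2cc(O)cc(O)c12 | starting material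
2 | 5-hydroxy-7-methoxy-4H-chromen-4-one | O=c1ccoc2cc(OC)cc(O)c12 | intermediate
3 | 7-methoxy-5-[(3-methylbut-2-en-1-yl)oxy]-4H-chromen-4-one | O=c1ccoc2cc(OC)cc(OCC=C(C)C)c12 | intermediate
4 | 5-hydroxy-7-methoxy-6-(3-methylbut-2-en-1-yl)-4H-chromen-4-one | O=c1ccoc2cc(OC)c(CC=C(C)C)c(O)c12 | intermediate
5 | 4-bromo-2-methoxyphenol | COc1cc(Br)ccc1O | starting material
6 | (4-bromo-2-methoxyphenoxy)tri(propan-2-yl)silane | COc1cc(Br)ccc1O[Si](C(C)C)(C(C)C)C(C)C | intermediate
7 | [3-methoxy-4-(triisopropylsilyloxy)phenyl]lithium | COc1cc([Li])ccc1O[Si](C(C)C)(C(C)C)C(C)C | intermediate (not isolated)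
8 | lithium [3-methoxy-4-(triisopropylsilyloxy)phenyl]tri(propan-2-yloxy)borate | [Li+].COc1cc([B-](OC(C)C)(OC(C)C)OC(C)C)ccc1O[Si](C(C)C)(C(C)C)C(C)C | intermediate (not isolated)
9 | [3-methoxy-4-(triisopropylsilyloxy)phenyl]boronic acid | COc1cc(B(O)O)ccc1O[Si](C(C)C)(C(C)C)C(C)C | intermediate
10 | (2S)-5-hydroxy-7-methoxy-2-[3-methoxy-4-(triisopropylsilyloxy)phenyl]-6-(3-methylbut-2-en-1-yl)-2,3-dihydro-4H-chromen-4-one | COc1cc([C@H]2Oc3cc(OC)c(CC=C(C)C)c(O)c3C(=O)C2)ccc1O[Si](C(C)C)(C(C)C)C(C)C | intermediate
11 | (2S)-7-methoxy-2-[3-methoxy-4-(triisopropylsilyloxy)phenyl]-6-(3-methylbut-2-en-1-yl)-4,5-bis(trimethylsilyloxy)-2H-chromene | COc1cc([C@H]2Oc3cc(OC)c(CC=C(C)C)c(O[Si](C)(C)C)c3C(O[Si](C)(C)C)=C2)ccc1O[Si](C(C)C)(C(C)C)C(C)C | intermediate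
12 | 3,4-epoxide of 11, oxirane oxygen on the ring face opposite to the 2-aryl group (C4 keeps its OSiMe3) | COc1cc([C@H]2Oc3cc(OC)c(CC=C(C)C)c(O[Si](C)(C)C)c3[C@]4(O[Si](C)(C)C)O[C@H]24)ccc1O[Si](C(C)C)(C(C)C)C(C)C | intermediate (not isolated)
13 | (2R,3R)-3,5-dihydroxy-2-(4-hydroxy-3-methoxyphenyl)-7-methoxy-6-(3-methylbut-2-en-1-yl)-2,3-dihydro-4H-chromen-4-one | COc1cc([C@H]2Oc3cc(OC)c(CC=C(C)C)c(O)c3C(=O)[C@@H]2O)ccc1O | target

**Total steps:** 8. **Longest linear sequence:** 6 (steps 1, 2, 3, 6, 7, 8).

**Steps most likely to fail**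

Step 6. The chiral diene may discriminate the enantiofaces of this 5-hydroxy-6,7-disubstituted chromone poorly, and base-mediated opening and re-closure of the pyranone ring during a slow addition may erode the enantiomeric purity further. The fallback moves stereocontrol from the C–C bond formation to a kinetic resolution. It sets out from 4 and 9, which are joined with the achiral, more active [Rh(OH)(cod)]2 (dioxane/H2O, 50 °C) to give the racemic flavanone F1. Asymmetric transfer hydrogenation (Cp*RhCl[(R,R)-TsDPEN], HCO2H/Et3N, EtOAc, rt, stopped near half conversion) should reduce the (2R) enantiomer faster, with hydride delivered anti to the aryl group, to the cis-(2R,4R)-flavan-4-ol F2. F2 is removed by chromatography, and the unreduced (2S)-ketone is compound 10, where the route is rejoined.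

Step 3. The prenyl cation released on the clay may recombine at C8 instead of C6 or be lost altogether, and the acidic surface may cyclise the new 5-OH onto the prenyl double bond. The fallback uses a concerted sigmatropic shift instead. It sets out from 2: O-allylation (allyl bromide, K2CO3, DMF) gives 5-(allyloxy)-7-methoxy-4H-chromen-4-one F3. Aromatic Claisen rearrangement (Eu(fod)3 cat., chlorobenzene, 120 °C) can only deliver the allyl group to C6 and should give 6-allyl-5-hydroxy-7-methoxy-4H-chromen-4-one F4. Cross-metathesis with 2-methylbut-2-ene (Grubbs second-generation catalyst, CH2Cl2, 40 °C) turns the allyl into the prenyl group and comes back to the route at 4.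

Step 7. Lewis-acid-assisted opening of the pyranone ring (ionisation of the benzylic C2–O1 bond or retro-oxa-Michael reaction of the O-silylated ketone) may scramble C2, and peri strain next to the 5-silyloxy group may leave the enol silylation incomplete. The fallback makes the silyl enol ether directly in the bond-forming event, so that no flavanone has to be enolised. It sets out from 4 and 6. Chromone 4 is silylated (TMSCl, Et3N, CH2Cl2) to 7-methoxy-6-(3-methylbut-2-en-1-yl)-5-(trimethylsilyloxy)-4H-chromen-4-one F5. Bromide 6 is converted (n-BuLi, THF, −78 °C; ZnCl2) into the arylzinc chloride F6. Rhodium-catalysed asymmetric 1,4-addition of F6 to F5 in the presence of TMSCl ([RhCl((S)-binap)]2, THF, 20 °C) should trap the enolate as its silyl ether and come back to the route at 11.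

**Further compounds**

F1 | step 6 | rac-5-hydroxy-7-methoxy-2-[3-methoxy-4-(triisopropylsilyloxy)phenyl]-6-(3-methylbut-2-en-1-yl)-2,3-dihydro-4H-chromen-4-one | COc1cc(C2Oc3cc(OC)c(CC=C(C)C)c(O)c3C(=O)C2)ccc1O[Si](C(C)C)(C(C)C)C(C)C
F2 | step 6 | (2R,4R)-7-methoxy-2-[3-methoxy-4-(triisopropylsilyloxy)phenyl]-6-(3-methylbut-2-en-1-yl)-3,4-dihydro-2H-chromene-4,5-diol | COc1cc([C@@H]2Oc3cc(OC)c(CC=C(C)C)c(O)c3[C@H](O)C2)ccc1O[Si](C(C)C)(C(C)C)C(C)C
F3 | step 3 | 5-(allyloxy)-7-methoxy-4H-chromen-4-one | O=c1ccoc2cc(OC)cc(OCC=C)c12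
F4 | step 3 | 6-allyl-5-hydroxy-7-methoxy-4H-chromen-4-one | O=c1ccoc2cc(OC)c(CC=C)c(O)c12
F5 | step 7 | 7-methoxy-6-(3-methylbut-2-en-1-yl)-5-(trimethylsilyloxy)-4H-chromen-4-one | O=c1ccoc2cc(OC)c(CC=C(C)C)c(O[Si](C)(C)C)c12
F6 | step 7 | [3-methoxy-4-(triisopropylsilyloxy)phenyl]zinc chloride | COc1cc([Zn]Cl)ccc1O[Si](C(C)C)(C(C)C)C(C)C
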